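**Plan**

1. Numbering (eudesmane): C4 bears the exocyclic CH2 (C15), C5 is the ring-fusion CH, C6 the free carbinol, C7 the isopropyl carbon, C9 the anisate carbinol, C10 the quaternary carbon with the angular methyl; ring A = C1–C5/C10, ring B = C5–C10.
2. Retrosynthesis: C4=CH2 goes back to C4=O; ring A is then cut at C1–C2 and C3–C4, which removes C2–C3 as ethylene and leaves a cis-fused cyclobutanone C4(=O)–C5–C10–C1; this is cut at C4–C5 and C1–C10 into dichloroketene and the C5=C10 alkene of ring B; ring B goes back to (R)-carvone.
3. Enabling feature: C4 (sp2, on C5) and C1 (a CH2 on quaternary C10, so a metal–C1 alkyl has no β-hydrogen) are 1,4-related across the cis ring fusion, and C2/C3 carry nothing, so a strained four-membered ketone can hold C4 and C1 together and take up ethylene between them.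
4. Forward: ring B first (hydrogenation, two carbonyl reductions, one allylic oxidation), then the four-membered ring on C5/C10, then ring A by two-carbon ring expansion, then methylenation and desilylation; the route is linear.
5. Stereochemistry: C7 comes from (R)-carvone; C9 and C6 are set by hydride delivery relative to the C7 isopropyl group; C5 and C10 are set together in the ketene cycloaddition anti to the two allylic oxygens; the key step creates no stereocentre and carries the cis fusion over.

Key step: step 9

Remark: the target SMILES is read as a cis-fused decalin in which C10–CH3, C5–H, C6–OH, C7–isopropyl and C9–O-anisoyl all lie on one face, i.e. (5S,6S,7R,9R,10R); the route is built for this isomer.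

**Route**

Step 1
Reactants: 1 (R)-(−)-carvone
Product: 2 (R)-carvotanacetone, (5R)-2-methyl-5-(propan-2-yl)cyclohex-2-en-1-one
Conditions: H2 (1 atm), RhCl(PPh3)3 (2 mol %), toluene, 25 °C
Reagents that add atoms: none
Why: Homogeneous catalytic hydrogenation with RhCl(PPh3)3 should saturate only the unhindered 1,1-disubstituted isopropenyl alkene and leave the conjugated trisubstituted enone alkene and the C7 stereocentre untouched.

Step 2
Reactants: 2 (R)-carvotanacetone
Product: 3 cis-carvotanacetol, (1R,5R)-2-methyl-5-(propan-2-yl)cyclohex-2-en-1-ol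
Conditions: NaBH4, CeCl3·7H2O, MeOH, −20 °C
Reagents that add atoms: none
Why: Luche 1,2-reduction, in which hydride adds axially to the half-chair with equatorial C7 isopropyl, should place the new C9 hydroxyl pseudo-equatorial and cis to the isopropyl group (sets C9, as in the carvone to cis-carveol case).

Step 3
Reactants: 3 cis-carvotanacetol; 4 4-methoxybenzoyl chloride
Product: 5 (1R,5R)-2-methyl-5-(propan-2-yl)cyclohex-2-en-1-yl 4-methoxybenzoate
Conditions: pyridine, DMAP (10 mol %), CH2Cl2, 0 → 25 °C
Reagents that add atoms: 4-methoxybenzoyl chloride, COc1ccc(cc1)C(Cl)=O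
Why: DMAP-catalysed acylation of the secondary allylic alcohol with retention installs the ester of the target at C9 at once, where it also serves as protecting group and deactivates the C9–H bond towards the next oxidation.

Step 4
Reactants: 5 allylic anisate; 6 chromium trioxide
Product: 7 (1R,5R)-2-methyl-4-oxo-5-(propan-2-yl)cyclohex-2-en-1-yl 4-methoxybenzoate
Conditions: CrO3, 3,5-dimethylpyrazole, CH2Cl2, −20 °C
Reagents that add atoms: chromium trioxide, O=[Cr](=O)=O
Why: Allylic oxidation by the hexavalent chromium–pyrazole complex should convert the only ring allylic CH2 (C6, on the CH end of the alkene whose other end C10 is fully substituted) into the enone carbonyl, the pattern of the Δ5-steroid to 7-ketone oxidation, while the non-basic medium keeps the now enolisable C7 centre in its cis (diequatorial) arrangement with C9.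

Step 5
Reactants: 7 enone
Product: 8 (1R,4S,5R)-4-hydroxy-2-methyl-5-(propan-2-yl)cyclohex-2-en-1-yl 4-methoxybenzoate
Conditions: LiBH(s-Bu)3 (L-Selectride, 1.1 equiv), THF, −78 °C; then AcOH (1 equiv) at −78 °C
Reagents that add atoms: none
Why: 1,2-Reduction by a bulky trialkylborohydride, for which conjugate delivery is blocked at the fully substituted β-carbon C10, should proceed by equatorial attack on the conformer with equatorial C7 isopropyl (the menthone to neomenthol sense) and give the axial C6 alcohol cis to the isopropyl group (sets C6), the cold acidic quench preventing acyl shift from O9.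

Step 6
Reactants: 8 allylic alcohol; 9 tert-butyldimethylsilyl trifluoromethanesulfonate
Product: 10 (1R,4S,5R)-4-[(tert-butyldimethylsilyl)oxy]-2-methyl-5-(propan-2-yl)cyclohex-2-en-1-yl 4-methoxybenzoate
Conditions: TBSOTf, 2,6-lutidine, CH2Cl2, −78 → 0 °C
Reagents that add atoms: tert-butyldimethylsilyl trifluoromethanesulfonate, CC(C)(C)[Si](C)(C)OS(=O)(=O)C(F)(F)F
Why: Silylation with the silyl triflate and a hindered base is the standard way to protect a hindered axial secondary alcohol and makes the C6 oxygen a poor leaving group for the ketone chemistry that follows.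

Step 7
Reactants: 10 silyl ether; 11 trichloroacetyl chloride
Product: 13 (1R,2R,4R,5S,6S)-5-[(tert-butyldimethylsilyl)oxy]-8,8-dichloro-1-methyl-7-oxo-4-(propan-2-yl)bicyclo[4.2.0]octan-2-yl 4-methoxybenzoate, via dichloroketene 12 (not isolated)
Conditions: Cl3CCOCl (3 equiv), zinc–copper couple, POCl3 (3 equiv), Et2O, ultrasound, 20–30 °C; filtered and used without chromatography
Reagents that add atoms: trichloroacetyl chloride, ClC(Cl)(Cl)C(Cl)=O
Why: Thermal [2+2] ketene–alkene cycloaddition of dichloroketene made in situ should bond the carbonyl carbon to the less substituted C5 and the CCl2 carbon to C10, on the face opposite the two allylic oxygen substituents at C6 and C9, which sets C5 and C10 together and fixes the cis fusion with C10–CH3 and C5–H on the oxygen-bearing face.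

Step 8
Reactants: 13 dichlorocyclobutanone
Product: 14 (1R,2R,4R,5S,6S)-5-[(tert-butyldimethylsilyl)oxy]-1-methyl-7-oxo-4-(propan-2-yl)bicyclo[4.2.0]octan-2-yl 4-methoxybenzoate
Conditions: Zn dust, AcOH, 25 °C
Reagents that add atoms: none
Why: Reductive dechlorination of the α,α-dichloroketone through its zinc enolate removes the activating chlorines at C1 without touching any stereocentre, the silyl ether or the ester.

Step 9
Reactants: 14 cis-fused cyclobutanone; 15 ethylene
Product: 16 (1R,3R,4S,4aS,8aR)-4-[(tert-butyldimethylsilyl)oxy]-8a-methyl-5-oxo-3-(propan-2-yl)decahydronaphthalen-1-yl 4-methoxybenzoate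
Conditions: [Rh(C2H4)2Cl]2 (5 mol %), P[3,5-(CF3)2C6H3]3 (24 mol %), 2-amino-3-picoline (30 mol %), ethylene (10 bar), 1,4-dioxane, 110 °C; then wet silica gel
Reagents that add atoms: ethylene, C=C
Why: Proposed new method: the strained ketone should condense reversibly with 2-amino-3-picoline to a ketimine whose pyridine nitrogen guides monovalent rhodium into the C4–C1 (acyl–CH2) bond of the four-membered ring, after which ethylene inserts into one Rh–C bond and C–C reductive elimination closes the other, so that C1–C2 and C3–C4 are made in the same turnover and imine exchange releases 16. The closest known reaction types are the rhodium-catalysed "cut-and-sew" coupling of cyclobutanones with tethered olefins and the rhodium-catalysed insertion of ethylene gas into the C(O)–CH2 bond of 1-indanones, both run with the same aminopyridine co-catalyst; the new element is the intermolecular use of ethylene on a saturated ring-fused cyclobutanone. Ring A is closed by two-carbon ring expansion of the four-membered ring to a six-membered one (a formal [4+2] of the C4–C5–C10–C1 unit with ethylene through a seven-membered rhodacycle), not by cyclisation of a chain. No new stereocentre is formed: C5 and C10 were fixed cis in step 7, neither belongs to the bond that is cleaved, and the cis fusion is carried into the decalin. The step needs site selectivity between the two acyl C–C bonds and chemoselectivity against CO extrusion and β-hydride loss: C4–C1 is the open CH2 side whereas C4–C5 is flanked by quaternary C10 and the C6 silyl ether, the rhodium alkyl at C1 has no β-hydrogen because C10 is quaternary, the ketimine disfavours decarbonylation, and ethylene pressure favours insertion. Ring strain of the cyclobutanone drives the C–C oxidative addition at a temperature the ester, the silyl ether and the C5–H centre should tolerate.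

Step 10
Reactants: 16 cis-decalone; 17 dibromomethane
Product: 18 (1R,3R,4S,4aS,8aR)-4-[(tert-butyldimethylsilyl)oxy]-8a-methyl-5-methylidene-3-(propan-2-yl)decahydronaphthalen-1-yl 4-methoxybenzoate
Conditions: preformed Zn/CH2Br2/TiCl4 reagent (THF, aged at 5 °C), CH2Cl2, 0 → 25 °C
Reagents that add atoms: dibromomethane, BrCBr
Why: Takai–Lombardo methylenation with the non-basic zinc–titanium methylene reagent should convert the hindered enolisable C4 ketone into the exocyclic alkene without epimerising C5, without eliminating the β-silyloxy group and without touching the ester.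

Step 11
Reactants: 18 silyl ether
Product: 19 target, (1R,3R,4S,4aS,8aR)-4-hydroxy-8a-methyl-5-methylidene-3-(propan-2-yl)decahydronaphthalen-1-yl 4-methoxybenzoate
Conditions: HF·pyridine, THF/pyridine, 0 → 25 °C
Reagents that add atoms: none
Why: Fluoride-mediated desilylation under mildly acidic buffered conditions should free the C6 hydroxyl while avoiding the basic conditions under which the anisoyl group could migrate from O9 to O6.

**Compound list**

1 | (R)-(−)-carvone, (5R)-2-methyl-5-(prop-1-en-2-yl)cyclohex-2-en-1-one | CC1=CC[C@@H](C(C)=C)CC1=O | starting material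
2 | (R)-carvotanacetone, (5R)-2-methyl-5-(propan-2-yl)cyclohex-2-en-1-one | CC1=CC[C@@H](C(C)C)CC1=O | intermediate
3 | cis-carvotanacetol, (1R,5R)-2-methyl-5-(propan-2-yl)cyclohex-2-en-1-ol | CC1=CC[C@@H](C(C)C)C[C@H]1O | intermediate
4 | 4-methoxybenzoyl chloride | COc1ccc(cc1)C(Cl)=O | starting material
5 | (1R,5R)-2-methyl-5-(propan-2-yl)cyclohex-2-en-1-yl 4-methoxybenzoate | CC1=CC[C@@H](C(C)C)C[C@H]1OC(=O)c2ccc(OC)cc2 | intermediate
6 | chromium trioxide | O=[Cr](=O)=O | starting material
7 | (1R,5R)-2-methyl-4-oxo-5-(propan-2-yl)cyclohex-2-en-1-yl 4-methoxybenzoate | CC1=CC(=O)[C@@H](C(C)C)C[C@H]1OC(=O)c2ccc(OC)cc2 | intermediate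
8 | (1R,4S,5R)-4-hydroxy-2-methyl-5-(propan-2-yl)cyclohex-2-en-1-yl 4-methoxybenzoate (OH, isopropyl and ester all cis) | CC1=C[C@@H](O)[C@@H](C(C)C)C[C@H]1OC(=O)c2ccc(OC)cc2 | intermediate
9 | tert-butyldimethylsilyl trifluoromethanesulfonate | CC(C)(C)[Si](C)(C)OS(=O)(=O)C(F)(F)F | starting material
10 | (1R,4S,5R)-4-[(tert-butyldimethylsilyl)oxy]-2-methyl-5-(propan-2-yl)cyclohex-2-en-1-yl 4-methoxybenzoate | CC1=C[C@@H](O[Si](C)(C)C(C)(C)C)[C@@H](C(C)C)C[C@H]1OC(=O)c2ccc(OC)cc2 | intermediate
11 | trichloroacetyl chloride | ClC(Cl)(Cl)C(Cl)=O | starting material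
12 | dichloroketene | ClC(Cl)=C=O | intermediate
13 | (1R,2R,4R,5S,6S)-5-[(tert-butyldimethylsilyl)oxy]-8,8-dichloro-1-methyl-7-oxo-4-(propan-2-yl)bicyclo[4.2.0]octan-2-yl 4-methoxybenzoate (cis-fused; four-membered ring anti to the three ring B substituents) | O=C1C(Cl)(Cl)[C@]2(C)[C@H]1[C@@H](O[Si](C)(C)C(C)(C)C)[C@@H](C(C)C)C[C@H]2OC(=O)c3ccc(OC)cc3 | intermediate
14 | (1R,2R,4R,5S,6S)-5-[(tert-butyldimethylsilyl)oxy]-1-methyl-7-oxo-4-(propan-2-yl)bicyclo[4.2.0]octan-2-yl 4-methoxybenzoate | O=C1C[C@]2(C)[C@H]1[C@@H](O[Si](C)(C)C(C)(C)C)[C@@H](C(C)C)C[C@H]2OC(=O)c3ccc(OC)cc3 | intermediate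
15 | ethylene | C=C | starting material
16 | (1R,3R,4S,4aS,8aR)-4-[(tert-butyldimethylsilyl)oxy]-8a-methyl-5-oxo-3-(propan-2-yl)decahydronaphthalen-1-yl 4-methoxybenzoate (cis-decalone) | O=C1CCC[C@]2(C)[C@H]1[C@@H](O[Si](C)(C)C(C)(C)C)[C@@H](C(C)C)C[C@H]2OC(=O)c3ccc(OC)cc3 | intermediate
17 | dibromomethane | BrCBr | starting material
18 | (1R,3R,4S,4aS,8aR)-4-[(tert-butyldimethylsilyl)oxy]-8a-methyl-5-methylidene-3-(propan-2-yl)decahydronaphthalen-1-yl 4-methoxybenzoate | C=C1CCC[C@]2(C)[C@H]1[C@@H](O[Si](C)(C)C(C)(C)C)[C@@H](C(C)C)C[C@H]2OC(=O)c3ccc(OC)cc3 | intermediate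
19 | (1R,3R,4S,4aS,8aR)-4-hydroxy-8a-methyl-5-methylidene-3-(propan-2-yl)decahydronaphthalen-1-yl 4-methoxybenzoate | C=C1CCC[C@]2(C)[C@H]1[C@@H](O)[C@@H](C(C)C)C[C@H]2OC(=O)c1ccc(OC)cc1 | target

**Step count and risks**

Total step count: 11. Longest linear sequence: 11 steps, from (R)-carvone.

Steps most likely to fail:

Step 9 (the proposed method). Rhodium may enter the wrong acyl C–C bond or extrude CO. The ketimine may also tautomerise to the enamine, which would epimerise C5 or expel the C6 silyloxy group by β-elimination. The fallback sets out from 14 and comes back at 16. It replaces the one two-carbon insertion by two successive one-carbon ring homologations with diazomethane, a known diazoalkane ketone homologation in which the less substituted α-carbon migrates. Diazomethane in Et2O/MeOH at 0 °C should expand 14 to the cis-fused hydrindanone F1, C1 migrating from C4 to the new carbon, which becomes C2. A second treatment with diazomethane under AlMe3 activation in CH2Cl2 at −78 °C should insert C3 between C4 and C2 and give 16. Neither step uses a base or an amine, so C5 should not be enolised.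

Step 7. The trisubstituted alkene is hindered and inductively deactivated by two allylic oxygens, so it may react too slowly with dichloroketene, while the zinc chloride formed may ionise the allylic anisate. The fallback sets out from 10 and comes back at 14, passing over 13 and step 8. N,N-Dimethylacetamide, Tf2O and 2,4,6-collidine in 1,2-dichloroethane at reflux should generate the N,N-dimethylketeniminium triflate F2, a cationic and more electrophilic two-carbon partner that needs no zinc. Its [2+2] cycloaddition to 10, with the same regiochemistry and the same facial preference, should give the cyclobutaniminium triflate F3. Hydrolysis with aqueous NaHCO3 should then give 14 directly, with no chlorine to remove.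

Step 5. Hydride may be delivered with poor facial selectivity, giving the C6 epimer by axial attack, or in the conjugate sense, or the intermediate alkoxide may take the anisoyl group over from O9. The fallback sets out from 7 and comes back at 8. It accepts the axial mode of attack and corrects C6 afterwards by substitution with inversion. Luche reduction (NaBH4, CeCl3·7H2O, MeOH, −40 °C) should give the equatorial C6 epimer F4. A Mitsunobu reaction with chloroacetic acid (PPh3, DIAD, toluene, 0 °C) should invert C6 and give the chloroacetate F5. Thiourea and NaHCO3 in EtOH should then remove the chloroacetyl group selectively in the presence of the anisate and give 8.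

Further compounds
F1 | step 9 | (3aS,4S,5R,7R,7aR)-4-[(tert-butyldimethylsilyl)oxy]-7a-methyl-3-oxo-5-(propan-2-yl)octahydro-1H-inden-7-yl 4-methoxybenzoate (cis-hydrindanone) | O=C1CC[C@]2(C)[C@H]1[C@@H](O[Si](C)(C)C(C)(C)C)[C@@H](C(C)C)C[C@H]2OC(=O)c3ccc(OC)cc3
F2 | step 7 | N,N-dimethylketeniminium trifluoromethanesulfonate | C=C=[N+](C)C.[O-]S(=O)(=O)C(F)(F)F
F3 | step 7 | N,N-dimethyliminium trifluoromethanesulfonate of cyclobutanone 14 (C=N+Me2 in place of C=O at C4) | C[N+](C)=C1C[C@]2(C)[C@H]1[C@@H](O[Si](C)(C)C(C)(C)C)[C@@H](C(C)C)C[C@H]2OC(=O)c3ccc(OC)cc3.[O-]S(=O)(=O)C(F)(F)F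
F4 | step 5 | (1R,4R,5R)-4-hydroxy-2-methyl-5-(propan-2-yl)cyclohex-2-en-1-yl 4-methoxybenzoate (C6 epimer of 8, OH trans to isopropyl) | CC1=C[C@H](O)[C@@H](C(C)C)C[C@H]1OC(=O)c2ccc(OC)cc2
F5 | step 5 | (1R,4S,5R)-4-(chloroacetoxy)-2-methyl-5-(propan-2-yl)cyclohex-2-en-1-yl 4-methoxybenzoate | CC1=C[C@@H](OC(=O)CCl)[C@@H](C(C)C)C[C@H]1OC(=O)c2ccc(OC)cc2
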